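The route rests on disconnecting the O1–C2 bond of the dihydropyran ring at the chromene oxidation level. In step 1 an alkenyl Grignard reagent adds to 4-bromosalicylaldehyde and the ortho-hydroxybenzylic allylic alcohol loses water to an ortho-quinone methide, whose oxa-6π electrocyclisation forms O1–C2 and the pyran ring in one operation. The step exploits the gem-dimethyl carbon C2 bonded to O1 of the benzo-fused pyran ring: exactly the terminus pattern of a 1-oxatriene closure, with no five-membered alternative. The C3=C4 alkene left behind takes the (S)-carbinol by Jacobsen epoxidation and benzylic hydride opening; two Suzuki couplings (diborylmethane, then a bromomaleimide) finish the target without protecting groups.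

Key step: step 1

Remark: chroman numbering is used throughout (O1, C2 with the two methyl groups, C3 carbinol, C4 benzylic CH2, C7 bearing the maleimidylmethyl group); the carbinol centre of the target is (S).

Step 1
Reactants: 1 4-bromo-2-hydroxybenzaldehyde; 2 2-methyl-1-propenylmagnesium bromide
Product: 5 7-bromo-2,2-dimethyl-2H-chromene, via benzylic allylic alcohol 3 (not isolated), via ortho-quinone methide 4 (not isolated)
Conditions: 2 (2.3 equiv), THF, 0 °C to rt; 1 M HCl quench; crude 3, PPTS (cat.), toluene, 60 °C
Reagents that add atoms: none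
Why: The first equivalent of 2 deprotonates the phenol (releasing 2-methylpropene) and the second adds 1,2 to the aldehyde (Grignard addition); on acidification the doubly activated benzylic allylic alcohol 3 ionises and loses water to the ortho-quinone methide 4, a benzo-fused 1-oxatriene (O1=C8a–C4a=C4–C3=C2Me2), which undergoes thermal disrotatory oxa-6π electrocyclisation to form the O1–C2 bond. The closest known reaction type is the ortho-quinone methide route to 2H-chromenes from salicylaldehydes and alkenyl metal reagents. The pyran ring closes in the pericyclic 6π mode (formally 6-endo at the dimethyl-bearing terminus), and rearomatisation of the benzene ring makes the closure irreversible. No stereocentre survives the step: the carbinol centre of 3 is destroyed on dehydration and 5 is achiral, the C3 stereocentre being installed by reagent control in steps 2 and 3. The step needs ring-size and positional fidelity: a six-membered ring is the only electrocyclic outcome, the site of annulation is fixed by the formyl group of 1 (ortho to OH, para to Br), and E/Z isomers of 4 should funnel through the reversible ionisation to the reactive Z form. The aryl bromide is inert to the alkenyl Grignard reagent at 0 °C and serves as the later coupling handle.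

Step 2
Reactants: 5 7-bromo-2,2-dimethyl-2H-chromene
Product: 6 (1aS,7bS)-5-bromo-2,2-dimethyl-1a,7b-dihydro-2H-oxireno[2,3-c]chromene, the (3S,4S)-3,4-epoxychroman
Conditions: (S,S)-(salen)MnCl [salen = N,N'-bis(3,5-di-tert-butylsalicylidene)cyclohexane-1,2-diamine dianion, trivalent manganese] (4 mol%), 4-phenylpyridine N-oxide (0.2 equiv), aq NaOCl (pH 11.3), CH2Cl2, 0 °C
Reagents that add atoms: sodium hypochlorite, [Na+].[O-]Cl
Why: Jacobsen–Katsuki epoxidation, for which the cis-disubstituted aryl-conjugated C3=C4 alkene of a 2,2-dimethylchromene is the privileged substrate class: the oxomanganese species formed from the (S,S)-catalyst should transfer oxygen to one enantioface and set C3 and C4 together as the cis-fused (3S,4S)-epoxide, the sense established for chromenes with this catalyst enantiomer.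

Step 3
Reactants: 6 (1aS,7bS)-5-bromo-2,2-dimethyl-1a,7b-dihydro-2H-oxireno[2,3-c]chromene
Product: 7 (3S)-7-bromo-2,2-dimethyl-3,4-dihydro-2H-chromen-3-ol
Conditions: LiAlH4 (1.0 equiv), THF, 0 °C; aqueous work-up
Reagents that add atoms: none
Why: Regioselective SN2 hydride opening of an aryl epoxide: hydride should attack the benzylic C4 (C3 is neopentyl and shielded by the gem-dimethyl group), the C3–O bond is never broken so the (S) configuration set in step 2 is carried over unchanged, and the aryl bromide is not reduced at 0 °C.

Step 4
Reactants: 7 (3S)-7-bromo-2,2-dimethyl-3,4-dihydro-2H-chromen-3-ol; 8 bis[(pinacolato)boryl]methane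
Product: 9 (3S)-2,2-dimethyl-7-[(4,4,5,5-tetramethyl-1,3,2-dioxaborolan-2-yl)methyl]-3,4-dihydro-2H-chromen-3-ol
Conditions: 8 (1.5 equiv), Pd[P(t-Bu)3]2 (5 mol%), 8 M aq KOH (2 equiv), 1,4-dioxane, rt
Reagents that add atoms: none
Why: Suzuki–Miyaura coupling of a geminal diborylmethane: the second boryl group accelerates transmetalation of one boron only, so the benzylic boronate 9 should not couple further at room temperature, and the free secondary alcohol and its stereocentre are unaffected.

Step 5
Reactants: 10 3,4-dibromo-1H-pyrrole-2,5-dione; 11 4-hydroxyphenylboronic acid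
Product: 12 3-bromo-4-(4-hydroxyphenyl)-1H-pyrrole-2,5-dione
Conditions: 10 (1.5 equiv), Pd(PPh3)4 (5 mol%), K3PO4 (3 equiv), 1,4-dioxane/H2O, 50 °C; work-up at pH 4
Reagents that add atoms: none
Why: Suzuki–Miyaura mono-arylation of a symmetrical vinylic dibromide: the electron-donating 4-hydroxyphenyl group introduced first should deactivate the remaining C–Br bond toward zerovalent palladium, and the excess of 10 further suppresses double arylation.

Step 6
Reactants: 9 (3S)-2,2-dimethyl-7-[(4,4,5,5-tetramethyl-1,3,2-dioxaborolan-2-yl)methyl]-3,4-dihydro-2H-chromen-3-ol; 12 3-bromo-4-(4-hydroxyphenyl)-1H-pyrrole-2,5-dione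
Product: 13 asperimide C, 3-(4-hydroxyphenyl)-4-{[(3S)-3-hydroxy-2,2-dimethyl-3,4-dihydro-2H-chromen-7-yl]methyl}-1H-pyrrole-2,5-dione
Conditions: 12 (1.2 equiv), Pd(OAc)2 (5 mol%), SPhos (10 mol%), K3PO4 (4 equiv), 1,4-dioxane/H2O (5:1), 70 °C; work-up at pH 4
Reagents that add atoms: none
Why: Benzyl (sp3) Suzuki–Miyaura coupling with an electron-rich biarylphosphine ligand: oxidative addition into the vinylic C–Br bond of 12 and transmetalation of the benzylic boronate should join the two fragments, the N–H and O–H groups being tolerated as their potassium salts (which also shield the imide from hydroxide), and no stereocentre is touched.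

Compound list
1 | 4-bromo-2-hydroxybenzaldehyde | O=Cc1ccc(Br)cc1O | starting material
2 | 2-methyl-1-propenylmagnesium bromide | CC(C)=C[Mg]Br | starting material
3 | racemic 5-bromo-2-(1-hydroxy-3-methylbut-2-en-1-yl)phenol (benzylic allylic alcohol) | CC(C)=CC(O)c1ccc(Br)cc1O | intermediate
4 | (6Z)-3-bromo-6-(3-methylbut-2-en-1-ylidene)cyclohexa-2,4-dien-1-one (ortho-quinone methide) | CC(C)=C/C=C1/C=CC(Br)=CC1=O | intermediate
5 | 7-bromo-2,2-dimethyl-2H-chromene | CC1(C)C=Cc2ccc(Br)cc2O1 | intermediate
6 | (1aS,7bS)-5-bromo-2,2-dimethyl-1a,7b-dihydro-2H-oxireno[2,3-c]chromene | CC1(C)Oc2cc(Br)ccc2[C@@H]3O[C@H]13 | intermediate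
7 | (3S)-7-bromo-2,2-dimethyl-3,4-dihydro-2H-chromen-3-ol | CC1(C)Oc2cc(Br)ccc2C[C@@H]1O | intermediate
8 | bis[(pinacolato)boryl]methane | CC1(C)OB(CB2OC(C)(C)C(C)(C)O2)OC1(C)C | starting material
9 | (3S)-2,2-dimethyl-7-[(4,4,5,5-tetramethyl-1,3,2-dioxaborolan-2-yl)methyl]-3,4-dihydro-2H-chromen-3-ol | CC1(C)Oc2cc(CB3OC(C)(C)C(C)(C)O3)ccc2C[C@@H]1O | intermediate
10 | 3,4-dibromo-1H-pyrrole-2,5-dione | O=C1NC(=O)C(Br)=C1Br | starting material
11 | 4-hydroxyphenylboronic acid | OB(O)c1ccc(O)cc1 | starting material
12 | 3-bromo-4-(4-hydroxyphenyl)-1H-pyrrole-2,5-dione | O=C1NC(=O)C(c2ccc(O)cc2)=C1Br | intermediate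
13 | asperimide C | CC1(C)Oc2cc(CC3=C(c4ccc(O)cc4)C(=O)NC3=O)ccc2C[C@@H]1O | target

Total step count: 6. Longest linear sequence: 5 steps (steps 1, 2, 3, 4 and 6).

Steps most likely to fail

Step 6. The benzylic boronate may undergo protodeboronation under the aqueous base faster than its slow two-electron transmetalation, and the acidic N–H and O–H groups of 12 may retard oxidative addition. The fallback sets out from 9: exchange of the pinacol ester with KHF2 (MeOH/H2O, rt) would give potassium {[(3S)-3-hydroxy-2,2-dimethyl-3,4-dihydro-2H-chromen-7-yl]methyl}trifluoroborate F1. Its photoredox/nickel dual-catalysed coupling with 12 (Ir[dF(CF3)ppy]2(bpy)PF6, NiCl2·glyme, 4,4'-di-tert-butyl-2,2'-bipyridine, 2,6-lutidine, acetone/MeOH, blue light, rt) generates a benzylic radical by single-electron oxidation, and nickel captures it without strong base. This comes back to the route at 13.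

Step 5. The second C–Br bond may also be arylated (over-coupling to the symmetrical bis-aryl maleimide), and the N–H dibromide may lose bromide to hydroxide or to the phenoxide by addition–elimination. The fallback sets out from 9 and 10 and reverses the order of the two couplings. Coupling of 9 with an excess of 10 under the conditions of step 6 would give 3-bromo-4-{[(3S)-3-hydroxy-2,2-dimethyl-3,4-dihydro-2H-chromen-7-yl]methyl}-1H-pyrrole-2,5-dione F2; the sluggish sp3 boronate should not couple twice. Arylation of F2 with an excess of 11 (Pd(PPh3)4, K3PO4, 1,4-dioxane/H2O, 70 °C) comes back to the route at 13.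

Step 3. Hydride may partition between C4 and C3 or reduce the aryl bromide. Aluminium Lewis acids may also trigger a 1,2-hydride shift to the ketone followed by unselective reduction, which would erode the enantiomeric purity. The fallback sets out from 6: a deliberate Meinwald rearrangement (BF3·OEt2 cat., CH2Cl2, −20 °C) would give 7-bromo-2,2-dimethyl-2H-chromen-3(4H)-one F3. Corey–Bakshi–Shibata reduction with the (R)-2-methyl-oxazaborolidine and BH3·SMe2 (THF, −20 °C), with the quaternary C2 as the large and the benzylic C4 as the small substituent, should reset the (S)-carbinol and comes back to the route at 7.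

Further compounds
F1 | step 6 | potassium {[(3S)-3-hydroxy-2,2-dimethyl-3,4-dihydro-2H-chromen-7-yl]methyl}trifluoroborate | CC1(C)Oc2cc(C[B-](F)(F)F)ccc2C[C@@H]1O.[K+]
F2 | step 5 | 3-bromo-4-{[(3S)-3-hydroxy-2,2-dimethyl-3,4-dihydro-2H-chromen-7-yl]methyl}-1H-pyrrole-2,5-dione | CC1(C)Oc2cc(CC3=C(Br)C(=O)NC3=O)ccc2C[C@@H]1O
F3 | step 3 | 7-bromo-2,2-dimethyl-2H-chromen-3(4H)-one | CC1(C)Oc2cc(Br)ccc2CC1=O
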